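**Retrosynthetic overview**

- Feature: C2 (bearing ring B and O1) and C3 (bearing OMe) are adjacent oxygenated stereocentres, and C3 sits on the acyl carbon C4. The unit O–C2–C3–C4(=O) is therefore the skeleton of a 4-aryl-3-methoxyoxetan-2-one made from methoxyketene and the ring B aldehyde.
- Disconnections: C4–C4a (intramolecular Friedel–Crafts acylation onto a symmetric ring A); O1–C2 (SN2 opening of the β-lactone by the ring A aryloxide, with inversion); C2–C3 plus a temporary C4–O bond (catalytic asymmetric ketene–aldehyde cycloaddition).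
- Ring order: rings A and B are bought as benzaldehydes; the sacrificial oxetanone ring is closed in step 4 and opened in step 5; ring C (pyranone) is closed last, in step 6.
- Protecting groups: benzyl on 6-O and 3′-O, methyl on 5-O. The ring A phenol is then mirror-symmetric, so the acylation has only one possible regiochemistry; BCl3 and then H2 complete the synthesis.

Key step: step 4

Assumption: the quinine-derived catalyst is taken to give the (3R,4S) lactone, by analogy with the sense of induction of the quinine series with simple ketenes; if the assay of 9 showed the opposite sense, the pseudoenantiomeric O-trimethylsilylquinidine would be used under the same conditions.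

**Route**

Step 1
Reactants: 1 syringaldehyde (4-hydroxy-3,5-dimethoxybenzaldehyde)
Product: 2 4-(benzyloxy)-3,5-dimethoxybenzaldehyde
Conditions: BnBr, K2CO3, DMF, 60 °C
Reagents that add atoms: benzyl bromide, BrCc1ccccc1
Why: Williamson etherification of the acidic 4-phenol, the only nucleophilic site, should proceed cleanly despite the two flanking methoxy groups.

Step 2
Reactants: 2 4-(benzyloxy)-3,5-dimethoxybenzaldehyde
Product: 4 4-(benzyloxy)-3,5-dimethoxyphenol, via aryl formate 3 (not isolated)
Conditions: mCPBA, CH2Cl2, 0 °C to rt; then K2CO3 (cat.), MeOH, rt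
Reagents that add atoms: mCPBA, OOC(=O)c1cccc(Cl)c1
Why: Baeyer–Villiger (Dakin-type) oxidation of an electron-rich benzaldehyde proceeds with aryl migration to the formate, which mild methanolysis should convert into the mirror-symmetric phenol.

Step 3
Reactants: 5 3-hydroxy-4,5-dimethoxybenzaldehyde
Product: 6 3-(benzyloxy)-4,5-dimethoxybenzaldehyde
Conditions: BnBr, K2CO3, DMF, 60 °C
Reagents that add atoms: benzyl bromide, BrCc1ccccc1
Why: Williamson etherification masks the only free phenol of ring B as a benzyl ether, which is inert to amine base, LiClO4, aryloxide, anhydride and BCl3 at low temperature and is removed at the end by hydrogenolysis.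

Step 4
Reactants: 6 3-(benzyloxy)-4,5-dimethoxybenzaldehyde; 7 methoxyacetyl chloride
Product: 9 (3R,4S)-4-[3-(benzyloxy)-4,5-dimethoxyphenyl]-3-methoxyoxetan-2-one, via methoxyketene 8 (not isolated)
Conditions: O-trimethylsilylquinine (TMSQn, 15 mol%), LiClO4 (1.5 equiv), i-Pr2NEt (2.5 equiv), 7 (2.0 equiv) added over 4 h, CH2Cl2/Et2O 2:1, −78 to −40 °C; cold filtration through a short pad of deactivated silica, used at once
Reagents that add atoms: none
Why: i-Pr2NEt dehydrochlorinates 7 to methoxyketene 8, to which the alkaloid nitrogen adds to give a chiral ammonium enolate; this adds through a lithium-bridged, closed chair-like transition state to the LiClO4-activated aldehyde 6, forming the C2–C3 bond (lactone C4–C3). The closest known reaction type is the cinchona alkaloid and Lewis acid co-catalysed acyl halide–aldehyde cyclocondensation (formal [2+2]) that gives cis-3,4-disubstituted β-lactones from monosubstituted ketenes, here extended to an alkoxyketene and an aryl aldehyde. The oxetanone ring closes by 4-exo-trig attack of the lithium alkoxide on the acylammonium carbon, which releases the catalyst. Lactone C3 (target C3, R) is set by the alkaloid, which shields one face of the enolate; lactone C4 (S, the inverse of target C2) follows from the closed transition state with the aryl group pseudo-equatorial, which gives the cis lactone. The step needs cross-addition to beat ketene dimerization, which slow addition of 7 and a non-enolizable aldehyde should secure, and cis over trans selectivity, which the closed transition state provides. The lactone must also survive: the 4′-methoxy group is twisted out of conjugation by its two ortho neighbours, so the aryl group should not ionize the benzylic C–O bond under LiClO4 at low temperature.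

Step 5
Reactants: 9 (3R,4S)-4-[3-(benzyloxy)-4,5-dimethoxyphenyl]-3-methoxyoxetan-2-one; 4 4-(benzyloxy)-3,5-dimethoxyphenol
Product: 10 (2R,3R)-3-[4-(benzyloxy)-3,5-dimethoxyphenoxy]-3-[3-(benzyloxy)-4,5-dimethoxyphenyl]-2-methoxypropanoic acid
Conditions: 4 (1.3 equiv), KOt-Bu (1.25 equiv), 18-crown-6 (1.3 equiv), DMF/THF, −40 °C; then cold solution of 9, −40 to −10 °C; 1 M HCl work-up at 0 °C
Reagents that add atoms: none
Why: Proposed new method: the crown-separated potassium aryloxide of 4 should attack the benzylic lactone C4 from the side opposite the ring oxygen (SN2, alkyl–oxygen cleavage), inverting that centre to the R configuration of target C2 and installing O1, while lactone C3 is untouched, so the 2,3-trans relationship results. Attack at the acyl carbon is expected to be reversible, because the aryl ester alkoxide can re-close to the lactone, whereas attack at C4 releases ring strain irreversibly as a carboxylate. The closest known reactions are the SN2 opening of 4-substituted β-lactones at C4 by azide, sulfonamide and thiolate nucleophiles, and the opening of β-propiolactone at its primary carbon by phenoxides.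

Step 6
Reactants: 10 (2R,3R)-3-[4-(benzyloxy)-3,5-dimethoxyphenoxy]-3-[3-(benzyloxy)-4,5-dimethoxyphenyl]-2-methoxypropanoic acid
Product: 12 (2R,3R)-6-(benzyloxy)-2-[3-(benzyloxy)-4,5-dimethoxyphenyl]-3,5,7-trimethoxy-2,3-dihydro-4H-chromen-4-one, via mixed trifluoroacetic anhydride 11 (not isolated)
Conditions: TFAA (2.0 equiv), CH2Cl2, 0 °C to rt
Reagents that add atoms: none
Why: Intramolecular Friedel–Crafts acylation through the mixed anhydride should close the six-membered ring C at either of the two equivalent ring A positions ortho to O1, each activated by two ortho and one para oxygen; this site is far more nucleophilic than ring B, where acylation would also need a five-membered ring, and the absence of a strong Lewis acid avoids decarbonylation of the α-methoxy acyl group and ionization at C2, so both stereocentres are carried through.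

Step 7
Reactants: 12 (2R,3R)-6-(benzyloxy)-2-[3-(benzyloxy)-4,5-dimethoxyphenyl]-3,5,7-trimethoxy-2,3-dihydro-4H-chromen-4-one
Product: 14 (2R,3R)-6-(benzyloxy)-2-[3-(benzyloxy)-4,5-dimethoxyphenyl]-5-hydroxy-3,7-dimethoxy-2,3-dihydro-4H-chromen-4-one, via 5-O-dichloroboryl chelate 13 (not isolated)
Conditions: BCl3 (1.5 equiv, 1 M in CH2Cl2), CH2Cl2, −78 to −20 °C; H2O work-up
Reagents that add atoms: none
Why: Carbonyl-directed demethylation: BCl3 bound to the C4 carbonyl should cleave only the peri 5-methoxy group, through a six-membered aryloxyboron chelate with chloride attack at the methyl carbon, as is well established for 5-methoxyflavonoids, while the aliphatic 3-methoxy group and the other aryl ethers are spared at low temperature; any partial loss of a benzyl group would be harmless, since step 8 removes both.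

Step 8
Reactants: 14 (2R,3R)-6-(benzyloxy)-2-[3-(benzyloxy)-4,5-dimethoxyphenyl]-5-hydroxy-3,7-dimethoxy-2,3-dihydro-4H-chromen-4-one
Product: 15 (2R,3R)-5,6-dihydroxy-2-(3-hydroxy-4,5-dimethoxyphenyl)-3,7-dimethoxy-2,3-dihydro-4H-chromen-4-one (CNP0075601.1)
Conditions: H2 (1 atm), Pd/C (10 wt% Pd), EtOAc/MeOH, rt, stopped after uptake of 2 equiv
Reagents that add atoms: none
Why: Hydrogenolysis of the two aryl benzyl ethers is much faster than cleavage of the cyclic benzylic C2–O1 bond or reduction of the hydrogen-bonded C4 ketone, and the reducing medium protects the 5,6-catechol from air oxidation, so the target should be released with both stereocentres intact.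

**Compound list**

1 | syringaldehyde (4-hydroxy-3,5-dimethoxybenzaldehyde) | COc1cc(C=O)cc(OC)c1O | starting material
2 | 4-(benzyloxy)-3,5-dimethoxybenzaldehyde | O=Cc1cc(OC)c(OCc2ccccc2)c(OC)c1 | intermediate
3 | 4-(benzyloxy)-3,5-dimethoxyphenyl formate | O=COc1cc(OC)c(OCc2ccccc2)c(OC)c1 | intermediate
4 | 4-(benzyloxy)-3,5-dimethoxyphenol | Oc1cc(OC)c(OCc2ccccc2)c(OC)c1 | intermediate
5 | 3-hydroxy-4,5-dimethoxybenzaldehyde | COc1cc(C=O)cc(O)c1OC | starting material
6 | 3-(benzyloxy)-4,5-dimethoxybenzaldehyde | O=Cc1cc(OCc2ccccc2)c(OC)c(OC)c1 | intermediate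
7 | methoxyacetyl chloride | COCC(Cl)=O | starting material
8 | methoxyketene | COC=C=O | intermediate
9 | (3R,4S)-4-[3-(benzyloxy)-4,5-dimethoxyphenyl]-3-methoxyoxetan-2-one (cis) | O=C1[C@H](OC)[C@H](c2cc(OCc3ccccc3)c(OC)c(OC)c2)O1 | intermediate
10 | (2R,3R)-3-[4-(benzyloxy)-3,5-dimethoxyphenoxy]-3-[3-(benzyloxy)-4,5-dimethoxyphenyl]-2-methoxypropanoic acid | OC(=O)[C@H](OC)[C@@H](c1cc(OCc2ccccc2)c(OC)c(OC)c1)Oc1cc(OC)c(OCc2ccccc2)c(OC)c1 | intermediate
11 | (2R,3R)-3-[4-(benzyloxy)-3,5-dimethoxyphenoxy]-3-[3-(benzyloxy)-4,5-dimethoxyphenyl]-2-methoxypropanoic trifluoroacetic anhydride | FC(F)(F)C(=O)OC(=O)[C@H](OC)[C@@H](c1cc(OCc2ccccc2)c(OC)c(OC)c1)Oc1cc(OC)c(OCc2ccccc2)c(OC)c1 | intermediate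
12 | (2R,3R)-6-(benzyloxy)-2-[3-(benzyloxy)-4,5-dimethoxyphenyl]-3,5,7-trimethoxy-2,3-dihydro-4H-chromen-4-one (2,3-trans) | COc1cc2c(c(OC)c1OCc1ccccc1)C(=O)[C@H](OC)[C@@H](c1cc(OCc3ccccc3)c(OC)c(OC)c1)O2 | intermediate
13 | (2R,3R)-6-(benzyloxy)-2-[3-(benzyloxy)-4,5-dimethoxyphenyl]-5-[(dichloroboranyl)oxy]-3,7-dimethoxy-2,3-dihydro-4H-chromen-4-one (boron chelated to the C4 carbonyl) | COc1cc2c(c(OB(Cl)Cl)c1OCc1ccccc1)C(=O)[C@H](OC)[C@@H](c1cc(OCc3ccccc3)c(OC)c(OC)c1)O2 | intermediate
14 | (2R,3R)-6-(benzyloxy)-2-[3-(benzyloxy)-4,5-dimethoxyphenyl]-5-hydroxy-3,7-dimethoxy-2,3-dihydro-4H-chromen-4-one | COc1cc2c(c(O)c1OCc1ccccc1)C(=O)[C@H](OC)[C@@H](c1cc(OCc3ccccc3)c(OC)c(OC)c1)O2 | intermediate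
15 | (2R,3R)-5,6-dihydroxy-2-(3-hydroxy-4,5-dimethoxyphenyl)-3,7-dimethoxy-2,3-dihydro-4H-chromen-4-one | COc1cc2c(c(O)c1O)C(=O)[C@H](OC)[C@@H](c1cc(O)c(OC)c(OC)c1)O2 | target

**Step count**

Total steps: 8. Longest linear sequence: 6 steps (steps 3, 4, 5, 6, 7, 8 from 5; equally steps 1, 2, 5, 6, 7, 8 from 1).

**Steps most likely to fail**

1. Step 5 (proposed new method). The aryloxide may attack the acyl carbon and the resulting aryl ester aldolate may fragment by retro-aldol cleavage instead of re-closing. The benzylic C–O bond may also ionize, leading to loss of CO2 to an enol ether or to substitution without clean inversion, and the ambident aryloxide may react through carbon. The fallback uses known chemistry, sets out from 9 and returns at 10. Lactone 9 would be opened at the acyl carbon with allyl alcohol (cat. K2CO3, 0 °C), with retention at both centres, to give allyl (2R,3S)-3-[3-(benzyloxy)-4,5-dimethoxyphenyl]-3-hydroxy-2-methoxypropanoate F1. A Mitsunobu etherification of F1 with phenol 4 (PPh3, DIAD, toluene, 0 °C) would invert the carbinol centre and give allyl (2R,3R)-3-[4-(benzyloxy)-3,5-dimethoxyphenoxy]-3-[3-(benzyloxy)-4,5-dimethoxyphenyl]-2-methoxypropanoate F2. Neutral deallylation with the zerovalent palladium complex Pd(PPh3)4 and morpholine in THF would then give acid 10 without exposing the β-aryloxy ester to base.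

2. Step 4. Dimerization or oligomerization of the very reactive methoxyketene may outrun its addition to the moderately electrophilic aryl aldehyde. Lithium chelation by the α-methoxy group may erode cis selectivity or enantioselectivity, and the product may decarboxylate during isolation. The fallback sets out from 6 and 7 and returns at 9. (R)-4-Benzyloxazolidin-2-one would be acylated with 7 (n-BuLi, THF, −78 °C) to give (R)-4-benzyl-3-(methoxyacetyl)oxazolidin-2-one F3. An Evans syn-aldol reaction of F3 with 6 (n-Bu2BOTf, i-Pr2NEt, CH2Cl2, −78 to 0 °C) would give (R)-4-benzyl-3-[(2R,3S)-3-[3-(benzyloxy)-4,5-dimethoxyphenyl]-3-hydroxy-2-methoxypropanoyl]oxazolidin-2-one F4. Cleavage with LiOH/H2O2 (THF/H2O, 0 °C) would give (2R,3S)-3-[3-(benzyloxy)-4,5-dimethoxyphenyl]-3-hydroxy-2-methoxypropanoic acid F5. Carboxyl-activating lactonization of F5 (PhSO2Cl, pyridine, 0 °C) proceeds with retention at both centres and would give the cis lactone 9.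

3. Step 6. The activated α-methoxy acyl group may lose CO, the liberated acid may ionize the benzylic C2–O bond with epimerization or loss of the aryloxy group, or acylation may occur in part on ring B. The fallback reverses the polarity of the ring closure, sets out from 10 and returns at 12. Monobromination of the most electron-rich position of ring A (NBS, MeCN, −30 °C) would give (2R,3R)-3-[4-(benzyloxy)-2-bromo-3,5-dimethoxyphenoxy]-3-[3-(benzyloxy)-4,5-dimethoxyphenyl]-2-methoxypropanoic acid F6. Amide formation (EDC·HCl, MeNHOMe·HCl, N-methylmorpholine, CH2Cl2) would give the Weinreb amide (2R,3R)-3-[4-(benzyloxy)-2-bromo-3,5-dimethoxyphenoxy]-3-[3-(benzyloxy)-4,5-dimethoxyphenyl]-N,2-dimethoxy-N-methylpropanamide F7. Bromine–lithium exchange (t-BuLi, THF, −95 °C) followed by Parham cyclization of the aryllithium onto the amide would give chromanone 12.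

**Further compounds**

F1 | step 5 | allyl (2R,3S)-3-[3-(benzyloxy)-4,5-dimethoxyphenyl]-3-hydroxy-2-methoxypropanoate | C=CCOC(=O)[C@H](OC)[C@@H](O)c1cc(OCc2ccccc2)c(OC)c(OC)c1
F2 | step 5 | allyl (2R,3R)-3-[4-(benzyloxy)-3,5-dimethoxyphenoxy]-3-[3-(benzyloxy)-4,5-dimethoxyphenyl]-2-methoxypropanoate | C=CCOC(=O)[C@H](OC)[C@@H](c1cc(OCc2ccccc2)c(OC)c(OC)c1)Oc1cc(OC)c(OCc2ccccc2)c(OC)c1
F3 | step 4 | (R)-4-benzyl-3-(methoxyacetyl)oxazolidin-2-one | COCC(=O)N1[C@H](Cc2ccccc2)COC1=O
F4 | step 4 | (R)-4-benzyl-3-[(2R,3S)-3-[3-(benzyloxy)-4,5-dimethoxyphenyl]-3-hydroxy-2-methoxypropanoyl]oxazolidin-2-one | O=C1OC[C@@H](Cc2ccccc2)N1C(=O)[C@H](OC)[C@@H](O)c1cc(OCc2ccccc2)c(OC)c(OC)c1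
F5 | step 4 | (2R,3S)-3-[3-(benzyloxy)-4,5-dimethoxyphenyl]-3-hydroxy-2-methoxypropanoic acid | OC(=O)[C@H](OC)[C@@H](O)c1cc(OCc2ccccc2)c(OC)c(OC)c1
F6 | step 6 | (2R,3R)-3-[4-(benzyloxy)-2-bromo-3,5-dimethoxyphenoxy]-3-[3-(benzyloxy)-4,5-dimethoxyphenyl]-2-methoxypropanoic acid | OC(=O)[C@H](OC)[C@@H](c1cc(OCc2ccccc2)c(OC)c(OC)c1)Oc1cc(OC)c(OCc2ccccc2)c(OC)c1Br
F7 | step 6 | (2R,3R)-3-[4-(benzyloxy)-2-bromo-3,5-dimethoxyphenoxy]-3-[3-(benzyloxy)-4,5-dimethoxyphenyl]-N,2-dimethoxy-N-methylpropanamide | CON(C)C(=O)[C@H](OC)[C@@H](c1cc(OCc2ccccc2)c(OC)c(OC)c1)Oc1cc(OC)c(OCc2ccccc2)c(OC)c1Br
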